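# Proposed total synthesis of kericembrenolide D

Cembrane numbering is used throughout. C1 is the ring carbon that carries the acrylate carbon C15, and C2 is the ring carbon that carries the lactone oxygen. C3=C4, C7=C8 and C11=C12 are the ring alkenes, with methyl groups C18, C19 and C20 on C4, C8 and C12. C6 carries the acetate and C14 the free hydroxyl. C16 is the lactone carbonyl and C17 the exocyclic methylene carbon.

## Analysis of the target

Kericembrenolide D is a 14-membered carbocycle (C1 to C14) with an α-methylene-γ-butyrolactone (O, C2, C1, C15, C16) fused trans across C1–C2. The ring holds three E-configured trisubstituted alkenes, so 10 of its 14 carbons are sp2 or allylic and transannular reactions are a real possibility. There are four stereocentres, all S: a contiguous triad C14(OH)–C1(H)–C2(O) and the remote, allylic C6 acetate. Within the triad, H1 and H2 are trans on the lactone and the C14 and C2 oxygens are 1,3-anti. Read as an allylation product, the C14 hydroxyl is syn to C2 when C15 is put in the main chain. The feature that decides the strategy is the unit C14(OH)–C1(H)–C15(=C17H2)–C16(=O)–O–C2. This is a β-(α-hydroxyalkyl)-α-methylene-γ-butyrolactone, that is, a homoallylic alcohol whose alkene is the exocyclic C15=C17. It is the retron of an allyl transfer from a 3-(metallomethyl)butenolide to a C14 aldehyde. The sensitive groups are the α-methylene lactone (Michael acceptor), the C6 allylic acetate (ionisable, and cleaved by hydride and basic nucleophiles) and the C14 hydroxyl, which is also γ to C16 and could translactonise. In butenolide precursors the doubly allylic C2–H is base-labile. The difficulty is to close a 14-membered ring while setting C1 and C14 relative to C2, with C6 fixed independently and all three alkenes E.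

## Retrosynthetic reasoning

**C1–C14 (28 to 27).** The ring is cut between C1 and C14, not at the lactone-forming C1–C2 bond. In the forward direction the stannane 27 carries the finished lactone, with C2 as its only stereocentre near the reaction site, and a C14 aldehyde. A boron Lewis acid triggers an anti-SE2′ attack of C1 on C14. This one operation closes the 14-membered ring, sets C1 and C14, moves the alkene from C1=C15 to C15=C17 and releases the free C14 hydroxyl, so 28 is formed without a protecting group. The cut was placed here for three reasons. The lactone regiochemistry is settled before ring closure. The planar butenolide gives C1 reliable facial control from C2. An open transition state gives the syn C14/C1 relationship the target needs. A closed chair transition state (chromium, zinc, boron) with this ring-locked allyl unit, where C2 is trans to C17, would put the C13 chain equatorial and give the C14 epimer. For that reason the nucleophile is tin and the activation is by a Lewis acid.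

**Functional group adjustment (27 to 23).** The aldehyde 27 comes from the primary alcohol 26. The stannane 26 comes from the allylic bromide 25. Bromide 25 comes from the diol 24 by a halogenation that touches only the allylic (C17) hydroxyl. Diol 24 comes from the bis-silyl ether 23, and 23 from 22 by acetylation of the only free hydroxyl (C6). No C–C bond is cut here. The order is set by the acetate, which has to be in place before the C14 oxygen is freed, and by the tin group, which is introduced after all acidic steps.

**Butenolide (22 to 19).** The lactone is opened at C15–C16 and O–C16 (carbonylative lactonisation of the Z-iodoalkenol 21). Iodoalkene 21 is traced to the alkyne 19 by hydroxyl-directed trans-hydroalumination and iodinolysis. This turns the butenolide with its exocyclic CH2O handle into a simple 1,4-dioxygenated alkyne and keeps the C2 carbinol as the only stereocentre of this part.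

**C2 stereocentre and C1–C2 (19 to 15 and 16).** The C2 carbinol comes from the ynone 18 by asymmetric transfer hydrogenation. The C1–C2 bond comes from acylation of the lithium acetylide 17 (from the commercial alkyne 16) with the morpholine amide 15. The amide was chosen so that the aldol product of the preceding step is already an acyl donor and no redox step is needed.

**C5–C6 (15 to 9 and 14).** A vinylogous Mukaiyama aldol between the enal 9 and the silyl dienolate 14 forms C5–C6, sets C6 by catalyst control and delivers the C3=C4 alkene with E geometry in the same step. A cut at C6–C7 would need a β,γ-unsaturated aldehyde and a separate alkene synthesis.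

**Terpene half (9 to 1, and 14 to 10 and 11).** The C6–C13 segment with both remaining E-alkenes (C7=C8, C11=C12) is bought as geranyl acetate 1. Allylic oxidation of the E-terminal methyl group gives 2, the bromide 3 follows, and a one-carbon hydroxymethyl homologation with the silane 4 (via 5 and 6) adds C14 and gives the diol 7. Chemoselective allylic oxidation (8) and silylation give 9. The dienolate 14 comes from the amide 12, made from acid chloride 10 and morpholine 11.

## Alternatives that were turned down

**Alternative 1:** the textbook route. Disconnection of C1–C2 and of the lactone O–C16 bond. The forward key step is an intramolecular chromium-mediated allylation of the seco-aldehyde A1 (a γ-substituted methyl 2-(bromomethyl)enoate with a C14 silyl ether and the C2 enal), followed by lactonisation of the new C2 alkoxide. It was turned down for four reasons.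
- Acyclic 2-(alkoxycarbonyl)allyl metals equilibrate and react through a chair in which the γ-substituent is cis to the CH2–metal group. That gives the syn adduct and so the cis-fused lactone, whereas the target needs anti/trans.
- In the σ-allyl form the metal sits on C1, β to the C14 silyloxy group, which opens a β-elimination path to a diene.
- The C14 stereocentre has to be made beforehand in any case, and its influence on the facial selectivity of a 14-membered closure cannot be predicted from the structure.
- After the closure two oxygens (C2 and C14) are γ to the ester, so the lactone regiochemistry is not fixed.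

**Alternative 2:** ring contraction. Disconnection of C1–C14 from the 17-membered cyclic allylic ether A2, with the ether oxygen between C14 and C17. The forward key step is a [2,3]-Wittig rearrangement that contracts 17 to 14 and would create C14–OH, C1 and the C15=C17 methylene together. It was turned down for three reasons.
- C13 is sp3, so C14–H has no activation, while C17–H is allylic. Deprotonation would occur on the wrong side of the oxygen. A tin–lithium exchange at C14 would repair this only at the price of a further stereocentre (an α-alkoxystannane) that must be made and carried.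
- The organolithium conditions exclude both the acetate and the lactone. C16 would have to enter as a protected CH2OH and be oxidised to the acid after the rearrangement, next to a free C14 hydroxyl.
- The macrocyclic ether itself needs a separate ring closure. The route to A2 and the redox steps after it cost more than the rearrangement saves.

**Alternative 3:** alkyne metathesis. Disconnection at C3/C4 as an alkyne. The forward key step is a ring-closing alkyne metathesis of the diyne A3 with [Mo(≡C–C6H4-4-OMe)(OSiPh3)3] to the cycloalkyne A4. This would be followed by a trans-hydrostannation directed by the C6 hydroxyl ([Cp*RuCl]4, Bu3SnH) and C-methylation of the alkenylstannane to give the E-alkene C3=C4. It was turned down for three reasons.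
- The ring closure builds no stereocentre. The whole triad C14/C1/C2 and the α-methylene lactone would have to be assembled in the open chain by separate stereoselective steps.
- The hydrostannation has a competing director (the propargylic lactone oxygen at C2), and the α-methylene lactone is itself an acceptor for tin hydride. Regiochemistry and chemoselectivity are therefore doubtful.
- Two methyl-capped alkynes have to be installed and three steps are spent after ring closure, so the route is clearly longer.

Key step: step 18

## Assumption

The bisphosphoramide Lewis base of step 8 is not a catalogue item. It is a known catalyst available in three steps from N,N′-dimethyl-1,1′-binaphthyl-2,2′-diamine, and its preparation is not counted.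

## Steps

Step 1
Reactants: 1 geranyl acetate [(2E)-3,7-dimethylocta-2,6-dien-1-yl acetate]
Product: 2 (2E,6E)-8-hydroxy-3,7-dimethylocta-2,6-dien-1-yl acetate
Conditions: SeO2 (0.1 equiv), t-BuOOH (70 % aq., 3 equiv), salicylic acid (0.1 equiv), CH2Cl2, rt
Reagents that add atoms: tert-butyl hydroperoxide, CC(C)(C)OO
Why: Catalytic selenium dioxide allylic oxidation (ene reaction then [2,3]-shift) attacks the terminal isopropylidene group at its E-methyl group, so the C11=C12 geometry is kept and C13 becomes a primary allylic alcohol. The allylic acetate and the internal alkene are expected to be untouched.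

Step 2
Reactants: 2 (2E,6E)-8-hydroxy-3,7-dimethylocta-2,6-dien-1-yl acetate
Product: 3 (2E,6E)-8-bromo-3,7-dimethylocta-2,6-dien-1-yl acetate
Conditions: CBr4, PPh3, CH2Cl2, 0 °C
Reagents that add atoms: carbon tetrabromide, BrC(Br)(Br)Br
Why: Appel bromination of a primary allylic alcohol runs under neutral conditions by SN2 at C13, so neither allylic transposition nor acetate loss is expected.

Step 3
Reactants: 3 (2E,6E)-8-bromo-3,7-dimethylocta-2,6-dien-1-yl acetate; 4 (chloromethyl)dimethyl(propan-2-yloxy)silane
Product: 7 (2E,6E)-3,7-dimethylnona-2,6-diene-1,9-diol, via Grignard reagent 5 (not isolated), via homoallylic silane 6 (not isolated)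
Conditions: 4, Mg, THF, rt; then 3, Li2CuCl4 (3 mol %), THF, −78 to 0 °C; then KHCO3, KF, 30 % H2O2, MeOH/THF, 40 °C; then K2CO3, MeOH, rt
Reagents that add atoms: hydrogen peroxide, OO
Why: The silylmethyl Grignard reagent is a hydroxymethyl anion equivalent; copper-catalysed coupling with a primary allylic bromide in THF should go at the α-carbon (C13) with retention of the E-alkene and adds C14. Tamao–Fleming oxidation of the alkoxysilane turns the C–Si bond into C14–OH without touching the alkenes, and the basic methanol frees the C6 hydroxyl.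

Step 4
Reactants: 7 (2E,6E)-3,7-dimethylnona-2,6-diene-1,9-diol
Product: 8 (2E,6E)-9-hydroxy-3,7-dimethylnona-2,6-dienal
Conditions: MnO2 (activated, excess), CH2Cl2, rt
Reagents that add atoms: none
Why: Activated manganese dioxide oxidises allylic alcohols far faster than saturated ones, so only C6 should become the enal while the homoallylic C14 hydroxyl stays.

Step 5
Reactants: 8 (2E,6E)-9-hydroxy-3,7-dimethylnona-2,6-dienal
Product: 9 (2E,6E)-9-[(tert-butyldimethylsilyl)oxy]-3,7-dimethylnona-2,6-dienal
Conditions: TBSCl, imidazole, CH2Cl2, 0 °C to rt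
Reagents that add atoms: tert-butyldimethylsilyl chloride, CC(C)(C)[Si](C)(C)Cl
Why: Standard silylation of the only hydroxyl; the silyl ether masks C14–OH against SiCl4, organolithium, hydride and acetylation in steps 8 to 13.

Step 6
Reactants: 10 3-methylbut-2-enoyl chloride; 11 morpholine
Product: 12 3-methyl-1-(morpholin-4-yl)but-2-en-1-one
Conditions: Et3N, CH2Cl2, 0 °C
Reagents that add atoms: none
Why: Simple N-acylation; the morpholine amide is chosen because it later reacts with an alkynyllithium as an acyl donor that stops at the ketone.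

Step 7
Reactants: 12 3-methyl-1-(morpholin-4-yl)but-2-en-1-one
Product: 14 4-[(1Z)-1-{[tert-butyl(dimethyl)silyl]oxy}-3-methylbuta-1,3-dien-1-yl]morpholine, via lithium dienolate 13 (not isolated)
Conditions: LDA, THF, −78 °C; then TBSCl, DMPU, −78 °C to rt
Reagents that add atoms: tert-butyldimethylsilyl chloride, CC(C)(C)[Si](C)(C)Cl
Why: γ-Deprotonation of the β,β-dimethyl enamide gives the extended amide enolate, which is silylated on oxygen to the N,O-silyl dienyl ketene acetal.

Step 8
Reactants: 9 (2E,6E)-9-[(tert-butyldimethylsilyl)oxy]-3,7-dimethylnona-2,6-dienal; 14 4-[(1Z)-1-{[tert-butyl(dimethyl)silyl]oxy}-3-methylbuta-1,3-dien-1-yl]morpholine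
Product: 15 (2E,5S,6E,10E)-13-[(tert-butyldimethylsilyl)oxy]-5-hydroxy-3,7,11-trimethyl-1-(morpholin-4-yl)trideca-2,6,10-trien-1-one
Conditions: SiCl4 (1.2 equiv), (S,S)-bisphosphoramide (5 mol %; two N,N′-dimethyl-1,1′-binaphthyl-2,2′-diamine-derived cyclic phosphoric triamide units joined through their third nitrogen atoms by an N,N′-dimethylpentane-1,5-diamine linker; the antipode expected to direct Si-face addition), i-Pr2NEt (0.1 equiv), CH2Cl2, −72 °C; aq. NaHCO3/KF work-up
Reagents that add atoms: none
Why: Lewis-base-activated SiCl4 catalysis of the vinylogous Mukaiyama aldol is established for amide-derived dienolates and conjugated aldehydes; attack is expected only at the γ-carbon (C5). The s-trans dienolate should give the E-alkene C3=C4, and the chiral phosphoramide-bound silyl cation differentiates the enal faces to set C6 as S.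

Step 9
Reactants: 15 (2E,5S,6E,10E)-13-[(tert-butyldimethylsilyl)oxy]-5-hydroxy-3,7,11-trimethyl-1-(morpholin-4-yl)trideca-2,6,10-trien-1-one; 16 tert-butyldimethyl(prop-2-yn-1-yloxy)silane
Product: 18 (5E,8S,9E,13E)-1,16-bis[(tert-butyldimethylsilyl)oxy]-8-hydroxy-6,10,14-trimethylhexadeca-5,9,13-trien-2-yn-4-one, via lithium acetylide 17 (not isolated)
Conditions: 16 (3.2 equiv), n-BuLi (3.1 equiv), THF, −78 °C; then 15, −78 to −30 °C; aq. NH4Cl
Reagents that add atoms: none
Why: Alkynyllithium reagents add 1,2 to morpholine amides and the tetrahedral intermediate holds until the quench, so the ynone forms without over-addition. One equivalent of acetylide is spent on the C6 hydroxyl, which is protected as its lithium alkoxide during the reaction.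

Step 10
Reactants: 18 (5E,8S,9E,13E)-1,16-bis[(tert-butyldimethylsilyl)oxy]-8-hydroxy-6,10,14-trimethylhexadeca-5,9,13-trien-2-yn-4-one
Product: 19 (4S,5E,8S,9E,13E)-1,16-bis[(tert-butyldimethylsilyl)oxy]-6,10,14-trimethylhexadeca-5,9,13-trien-2-yne-4,8-diol
Conditions: RuCl[(S,S)-TsDPEN](p-cymene) (3 mol %; TsDPEN = N-tosyl-1,2-diphenylethylenediamine), KOH (3 mol %), i-PrOH, rt
Reagents that add atoms: none
Why: Noyori asymmetric transfer hydrogenation reduces alkynyl ketones chemoselectively at C=O. With the alkyne as the recognised unsaturated group the (S,S)-catalyst is expected to give the S carbinol at C2, by analogy with alkyl alkynyl ketones; the near-neutral medium avoids isomerisation of the ynone.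

Step 11
Reactants: 19 (4S,5E,8S,9E,13E)-1,16-bis[(tert-butyldimethylsilyl)oxy]-6,10,14-trimethylhexadeca-5,9,13-trien-2-yne-4,8-diol
Product: 21 (2Z,4S,5E,8S,9E,13E)-1,16-bis[(tert-butyldimethylsilyl)oxy]-2-iodo-6,10,14-trimethylhexadeca-2,5,9,13-tetraene-4,8-diol, via cyclic alkenylaluminate 20 (not isolated)
Conditions: NaAlH2(OCH2CH2OCH3)2 (4 equiv), THF, 0 °C to rt; then I2, THF, −78 °C
Reagents that add atoms: iodine, II
Why: The C2 alkoxide binds aluminium and delivers hydride to the proximal alkyne carbon (C1) in a trans-hydroalumination, leaving aluminium on C15 in a five-membered chelate. Iodinolysis with retention gives the iodoalkene with iodine cis to the carbinol carbon, the geometry needed for lactone closure.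

Step 12
Reactants: 21 (2Z,4S,5E,8S,9E,13E)-1,16-bis[(tert-butyldimethylsilyl)oxy]-2-iodo-6,10,14-trimethylhexadeca-2,5,9,13-tetraene-4,8-diol
Product: 22 (5S)-3-{[(tert-butyldimethylsilyl)oxy]methyl}-5-[(1E,4S,5E,9E)-12-[(tert-butyldimethylsilyl)oxy]-4-hydroxy-2,6,10-trimethyldodeca-1,5,9-trien-1-yl]furan-2(5H)-one
Conditions: PdCl2(PPh3)2 (5 mol %), CO (1 atm), Et3N (2 equiv), THF, 50 °C
Reagents that add atoms: carbon monoxide, [C-]#[O+]
Why: Oxidative addition of zerovalent palladium into the C–I bond, CO insertion and capture of the acylpalladium by the cis C2 hydroxyl (5-exo) give the butenolide. The C6 hydroxyl would have to close a nine-membered ring and should not compete, and triethylamine is too weak a base to touch the doubly allylic C2–H.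

Step 13
Reactants: 22 (5S)-3-{[(tert-butyldimethylsilyl)oxy]methyl}-5-[(1E,4S,5E,9E)-12-[(tert-butyldimethylsilyl)oxy]-4-hydroxy-2,6,10-trimethyldodeca-1,5,9-trien-1-yl]furan-2(5H)-one
Product: 23 (1E,4S,5E,9E)-12-[(tert-butyldimethylsilyl)oxy]-1-[(2S)-4-{[(tert-butyldimethylsilyl)oxy]methyl}-5-oxo-2,5-dihydrofuran-2-yl]-2,6,10-trimethyldodeca-1,5,9-trien-4-yl acetate
Conditions: Ac2O, pyridine, DMAP (5 mol %), CH2Cl2, 0 °C
Reagents that add atoms: acetic anhydride, CC(=O)OC(C)=O
Why: The C6 hydroxyl is the only free hydroxyl, so the acetate of the target goes on without selectivity problems and without change at the stereocentre. It is placed here because every later step is free of hydride and of strong nucleophiles.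

Step 14
Reactants: 23 (1E,4S,5E,9E)-12-[(tert-butyldimethylsilyl)oxy]-1-[(2S)-4-{[(tert-butyldimethylsilyl)oxy]methyl}-5-oxo-2,5-dihydrofuran-2-yl]-2,6,10-trimethyldodeca-1,5,9-trien-4-yl acetate
Product: 24 (1E,4S,5E,9E)-12-hydroxy-1-[(2S)-4-(hydroxymethyl)-5-oxo-2,5-dihydrofuran-2-yl]-2,6,10-trimethyldodeca-1,5,9-trien-4-yl acetate
Conditions: (+)-10-camphorsulfonic acid (0.1 equiv), MeOH/CH2Cl2 1:1, 0 °C
Reagents that add atoms: none
Why: Acid-catalysed methanolysis removes both primary silyl ethers; at 0 °C with catalytic acid the acetate and the butenolide should survive. Fluoride is avoided because of the base-sensitive C2–H.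

Step 15
Reactants: 24 (1E,4S,5E,9E)-12-hydroxy-1-[(2S)-4-(hydroxymethyl)-5-oxo-2,5-dihydrofuran-2-yl]-2,6,10-trimethyldodeca-1,5,9-trien-4-yl acetate
Product: 25 (1E,4S,5E,9E)-1-[(2S)-4-(bromomethyl)-5-oxo-2,5-dihydrofuran-2-yl]-12-hydroxy-2,6,10-trimethyldodeca-1,5,9-trien-4-yl acetate
Conditions: N-bromosuccinimide (1.3 equiv), Me2S (1.5 equiv), CH2Cl2, −20 to 0 °C
Reagents that add atoms: N-bromosuccinimide, O=C1CCC(=O)N1Br
Why: In the Corey–Kim halogenation only the alkoxysulfonium salt of an allylic alcohol collapses to the halide at low temperature; that of the saturated C14 alcohol reverts on work-up. The same reagent pair is the usual way from 2-(hydroxymethyl)enoates to 2-(bromomethyl)enoates, and the sulfide-bound bromine should leave the electron-rich alkenes alone.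

Step 16
Reactants: 25 (1E,4S,5E,9E)-1-[(2S)-4-(bromomethyl)-5-oxo-2,5-dihydrofuran-2-yl]-12-hydroxy-2,6,10-trimethyldodeca-1,5,9-trien-4-yl acetate
Product: 26 (1E,4S,5E,9E)-12-hydroxy-2,6,10-trimethyl-1-{(2S)-5-oxo-4-[(tributylstannyl)methyl]-2,5-dihydrofuran-2-yl}dodeca-1,5,9-trien-4-yl acetate
Conditions: (Bu3Sn)2 (2 equiv), Pd2(dba)3 (2.5 mol %), THF, rt
Reagents that add atoms: hexabutyldistannane, CCCC[Sn](CCCC)(CCCC)[Sn](CCCC)(CCCC)CCCC
Why: Palladium-catalysed stannylation of an allylic bromide with a distannane: oxidative addition gives the 2-acyl-π-allyl complex, which takes tin at the unhindered terminus C17 so that the alkene stays in the ring and in conjugation. Without phosphine and at room temperature the secondary allylic acetate at C6 should not ionise.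

Step 17
Reactants: 26 (1E,4S,5E,9E)-12-hydroxy-2,6,10-trimethyl-1-{(2S)-5-oxo-4-[(tributylstannyl)methyl]-2,5-dihydrofuran-2-yl}dodeca-1,5,9-trien-4-yl acetate
Product: 27 (1E,4S,5E,9E)-2,6,10-trimethyl-12-oxo-1-{(2S)-5-oxo-4-[(tributylstannyl)methyl]-2,5-dihydrofuran-2-yl}dodeca-1,5,9-trien-4-yl acetate
Conditions: Dess–Martin periodinane (1.3 equiv), NaHCO3, CH2Cl2, 0 °C; used crude
Reagents that add atoms: none
Why: Buffered Dess–Martin oxidation gives the β,γ-unsaturated aldehyde under near-neutral conditions, which should avoid migration of the C11=C12 alkene into conjugation and protodestannylation.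

Step 18
Reactants: 27 (1E,4S,5E,9E)-2,6,10-trimethyl-12-oxo-1-{(2S)-5-oxo-4-[(tributylstannyl)methyl]-2,5-dihydrofuran-2-yl}dodeca-1,5,9-trien-4-yl acetate
Product: 28 kericembrenolide D [(1S,2S,3E,6S,7E,11E,14S)-6-acetoxy-14-hydroxycembra-3,7,11,15(17)-tetraen-16,2-olide]
Conditions: BF3·OEt2 (3 equiv), CH2Cl2, −78 °C, 27 added by syringe pump to a final 1 mM; aq. NaHCO3
Reagents that add atoms: none
Why: BF3 binds the aldehyde oxygen and the γ-carbon C1 of the allylstannane (C17–C15=C1) attacks C14 in an anti-SE2′ process; the C17–Sn bond breaks, the alkene moves to C15=C17 and hydrolysis of the boron alkoxide on work-up should give 28 directly. The closest known reaction types are the BF3-promoted addition of 2-(alkoxycarbonyl)allylstannanes to aldehydes and the Lewis-acid-promoted intramolecular allylstannane–aldehyde addition used to close 14-membered carbocycles at high dilution. The 14-membered ring is closed by the C1–C14 bond in a 14-exo-trig mode with the carbonyl oxygen outside the ring, and because the lactone is already in place no choice between the C2 and C14 oxygens arises. C1 is controlled by C2: the planar butenolide is attacked on the face anti to the C3 alkenyl substituent, with tin leaving from the opposite face, which puts H1 trans to H2. C14 is controlled by an open antiperiplanar transition state in which the C=O is anti to C1=C15, the C13 chain lies gauche to H1 and anti to C2, and the aldehyde hydrogen takes the crowded sector over the lactone between C15 and C2; this is the syn mode usual for Lewis-acid-promoted additions of γ-substituted allylstannanes and gives 14S. A closed chair with this ring-locked allyl unit would instead place C13 equatorial and lead to the C14 epimer, which is why tin and a Lewis acid are used and not chromium or zinc. The step needs ring closure over oligomerisation (high dilution, slow addition), activation of the aldehyde over the lactone and the acetate (the aldehyde is the strongest Lewis base, −78 °C) and reaction of the stannane in preference to the three trialkyl alkenes (the stannane is far more nucleophilic). The anti arrangement of C13–C14–C1–C2 in the favoured transition state is one that a 14-membered ring accommodates without strain.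

## Compound list

1 | geranyl acetate, (2E)-3,7-dimethylocta-2,6-dien-1-yl acetate | CC(C)=CCC/C(C)=C/COC(C)=O | starting material
2 | (2E,6E)-8-hydroxy-3,7-dimethylocta-2,6-dien-1-yl acetate | OC/C(C)=C/CC/C(C)=C/COC(C)=O | intermediate
3 | (2E,6E)-8-bromo-3,7-dimethylocta-2,6-dien-1-yl acetate | BrC/C(C)=C/CC/C(C)=C/COC(C)=O | intermediate
4 | (chloromethyl)dimethyl(propan-2-yloxy)silane | CC(C)O[Si](C)(C)CCl | starting material
5 | {[dimethyl(propan-2-yloxy)silyl]methyl}magnesium chloride | CC(C)O[Si](C)(C)C[Mg]Cl | intermediate (not isolated)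
6 | (2E,6E)-9-[dimethyl(propan-2-yloxy)silyl]-3,7-dimethylnona-2,6-dien-1-yl acetate | CC(C)O[Si](C)(C)CC/C(C)=C/CC/C(C)=C/COC(C)=O | intermediate (not isolated)
7 | (2E,6E)-3,7-dimethylnona-2,6-diene-1,9-diol | OCC/C(C)=C/CC/C(C)=C/CO | intermediate
8 | (2E,6E)-9-hydroxy-3,7-dimethylnona-2,6-dienal | OCC/C(C)=C/CC/C(C)=C/C=O | intermediate
9 | (2E,6E)-9-[(tert-butyldimethylsilyl)oxy]-3,7-dimethylnona-2,6-dienal | CC(C)(C)[Si](C)(C)OCC/C(C)=C/CC/C(C)=C/C=O | intermediate
10 | 3-methylbut-2-enoyl chloride | CC(C)=CC(=O)Cl | starting material
11 | morpholine | C1COCCN1 | starting material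
12 | 3-methyl-1-(morpholin-4-yl)but-2-en-1-one | CC(C)=CC(=O)N1CCOCC1 | intermediate
13 | lithium (1Z)-3-methyl-1-(morpholin-4-yl)buta-1,3-dien-1-olate | C=C(C)/C=C(\O[Li])N1CCOCC1 | intermediate (not isolated)
14 | 4-[(1Z)-1-{[tert-butyl(dimethyl)silyl]oxy}-3-methylbuta-1,3-dien-1-yl]morpholine | C=C(C)/C=C(\O[Si](C)(C)C(C)(C)C)N1CCOCC1 | intermediate
15 | (2E,5S,6E,10E)-13-[(tert-butyldimethylsilyl)oxy]-5-hydroxy-3,7,11-trimethyl-1-(morpholin-4-yl)trideca-2,6,10-trien-1-one | CC(C)(C)[Si](C)(C)OCC/C(C)=C/CC/C(C)=C/[C@@H](O)C/C(C)=C/C(=O)N1CCOCC1 | intermediate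
16 | tert-butyldimethyl(prop-2-yn-1-yloxy)silane | C#CCO[Si](C)(C)C(C)(C)C | starting material
17 | {3-[(tert-butyldimethylsilyl)oxy]prop-1-yn-1-yl}lithium | [Li]C#CCO[Si](C)(C)C(C)(C)C | intermediate (not isolated)
18 | (5E,8S,9E,13E)-1,16-bis[(tert-butyldimethylsilyl)oxy]-8-hydroxy-6,10,14-trimethylhexadeca-5,9,13-trien-2-yn-4-one | CC(C)(C)[Si](C)(C)OCC/C(C)=C/CC/C(C)=C/[C@@H](O)C/C(C)=C/C(=O)C#CCO[Si](C)(C)C(C)(C)C | intermediate
19 | (4S,5E,8S,9E,13E)-1,16-bis[(tert-butyldimethylsilyl)oxy]-6,10,14-trimethylhexadeca-5,9,13-trien-2-yne-4,8-diol | CC(C)(C)[Si](C)(C)OCC/C(C)=C/CC/C(C)=C/[C@@H](O)C/C(C)=C/[C@H](O)C#CCO[Si](C)(C)C(C)(C)C | intermediate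
20 | sodium 2,2-bis(2-methoxyethoxy)-2,5-dihydro-1,2-oxaaluminol-2-uide from 19 (aluminium on C15 and on the C2 oxygen; the C6 hydroxyl is drawn protonated) | CC(C)(C)[Si](C)(C)OCC/C(C)=C/CC/C(C)=C/[C@@H](O)C/C(C)=C/[C@@H]1O[Al-](OCCOC)(OCCOC)C(CO[Si](C)(C)C(C)(C)C)=C1.[Na+] | intermediate (not isolated)
21 | (2Z,4S,5E,8S,9E,13E)-1,16-bis[(tert-butyldimethylsilyl)oxy]-2-iodo-6,10,14-trimethylhexadeca-2,5,9,13-tetraene-4,8-diol | CC(C)(C)[Si](C)(C)OCC/C(C)=C/CC/C(C)=C/[C@@H](O)C/C(C)=C/[C@H](O)/C=C(\I)CO[Si](C)(C)C(C)(C)C | intermediate
22 | (5S)-3-{[(tert-butyldimethylsilyl)oxy]methyl}-5-[(1E,4S,5E,9E)-12-[(tert-butyldimethylsilyl)oxy]-4-hydroxy-2,6,10-trimethyldodeca-1,5,9-trien-1-yl]furan-2(5H)-one | CC(C)(C)[Si](C)(C)OCC/C(C)=C/CC/C(C)=C/[C@@H](O)C/C(C)=C/[C@@H]1OC(=O)C(CO[Si](C)(C)C(C)(C)C)=C1 | intermediate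
23 | (1E,4S,5E,9E)-12-[(tert-butyldimethylsilyl)oxy]-1-[(2S)-4-{[(tert-butyldimethylsilyl)oxy]methyl}-5-oxo-2,5-dihydrofuran-2-yl]-2,6,10-trimethyldodeca-1,5,9-trien-4-yl acetate | CC(C)(C)[Si](C)(C)OCC/C(C)=C/CC/C(C)=C/[C@@H](OC(C)=O)C/C(C)=C/[C@@H]1OC(=O)C(CO[Si](C)(C)C(C)(C)C)=C1 | intermediate
24 | (1E,4S,5E,9E)-12-hydroxy-1-[(2S)-4-(hydroxymethyl)-5-oxo-2,5-dihydrofuran-2-yl]-2,6,10-trimethyldodeca-1,5,9-trien-4-yl acetate | OCC/C(C)=C/CC/C(C)=C/[C@@H](OC(C)=O)C/C(C)=C/[C@@H]1OC(=O)C(CO)=C1 | intermediate
25 | (1E,4S,5E,9E)-1-[(2S)-4-(bromomethyl)-5-oxo-2,5-dihydrofuran-2-yl]-12-hydroxy-2,6,10-trimethyldodeca-1,5,9-trien-4-yl acetate | OCC/C(C)=C/CC/C(C)=C/[C@@H](OC(C)=O)C/C(C)=C/[C@@H]1OC(=O)C(CBr)=C1 | intermediate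
26 | (1E,4S,5E,9E)-12-hydroxy-2,6,10-trimethyl-1-{(2S)-5-oxo-4-[(tributylstannyl)methyl]-2,5-dihydrofuran-2-yl}dodeca-1,5,9-trien-4-yl acetate | OCC/C(C)=C/CC/C(C)=C/[C@@H](OC(C)=O)C/C(C)=C/[C@@H]1OC(=O)C(C[Sn](CCCC)(CCCC)CCCC)=C1 | intermediate
27 | (1E,4S,5E,9E)-2,6,10-trimethyl-12-oxo-1-{(2S)-5-oxo-4-[(tributylstannyl)methyl]-2,5-dihydrofuran-2-yl}dodeca-1,5,9-trien-4-yl acetate | O=CC/C(C)=C/CC/C(C)=C/[C@@H](OC(C)=O)C/C(C)=C/[C@@H]1OC(=O)C(C[Sn](CCCC)(CCCC)CCCC)=C1 | intermediate
28 | kericembrenolide D, (1S,2S,3E,6S,7E,11E,14S)-6-acetoxy-14-hydroxycembra-3,7,11,15(17)-tetraen-16,2-olide | C=C1C(=O)O[C@H]2/C=C(\C)C[C@H](OC(C)=O)/C=C(\C)CC/C=C(\C)C[C@H](O)[C@H]12 | target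

## Step count and risk

Total step count: 18. Longest linear sequence: 16 steps (steps 1 to 5 and 8 to 18); steps 6 and 7 form the two-step side branch to 14.

**Step 18 (key step).** The most likely failure is that ring closure is slow at 1 mM. Protodestannylation of the allylstannane, or Lewis-acid-induced migration of the C11=C12 alkene into conjugation with the aldehyde, would then outrun the formation of the C1–C14 bond. A second risk is loss of simple diastereoselection at C14 if a closed, tin-to-oxygen-coordinated arrangement competes with the open transition state. The fallback sets out from 25 and gives up the Lewis acid. Oxidation of 25 with Dess–Martin periodinane would give the bromo aldehyde (1E,4S,5E,9E)-1-[(2S)-4-(bromomethyl)-5-oxo-2,5-dihydrofuran-2-yl]-2,6,10-trimethyl-12-oxododeca-1,5,9-trien-4-yl acetate F1. This would be closed under Nozaki–Hiyama conditions (CrCl2, THF, high dilution, rt), which are neutral and reliable for 14-membered rings. The closed chair of the allylchromium species is expected to give mainly 14-epi-kericembrenolide D F2. The C14 centre would then be inverted by a Mitsunobu reaction with formic acid (PPh3, diisopropyl azodicarboxylate) to the 14-O-formate of kericembrenolide D F3. Mild methanolysis (KHCO3, MeOH, 0 °C) cleaves the formate in the presence of the acetate and returns to the route at 28.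

**Step 8.** The most likely failure is slow turnover or incomplete facial discrimination with the β,β-disubstituted enal 9, with some attack at the α-carbon of the dienolate. The fallback sets out from 9 and 14 and moves the stereocontrol to a ketone reduction. An uncatalysed-in-the-chiral-sense vinylogous Mukaiyama aldol with BF3·OEt2 (CH2Cl2, −78 °C) would give the racemic hydroxy amide (2E,6E,10E)-13-[(tert-butyldimethylsilyl)oxy]-5-hydroxy-3,7,11-trimethyl-1-(morpholin-4-yl)trideca-2,6,10-trien-1-one F4. Dess–Martin oxidation would give the keto amide (2E,6E,10E)-13-[(tert-butyldimethylsilyl)oxy]-3,7,11-trimethyl-1-(morpholin-4-yl)trideca-2,6,10-triene-1,5-dione F5. CBS reduction with (R)-2-methyl-CBS-oxazaborolidine and catecholborane (alkenyl as the large group, CH2 as the small group) returns to the route at 15.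

**Step 10.** The most likely failure is poor discrimination between the alkynyl and the alkenyl flank of the cross-conjugated ketone, or competing conjugate reduction. The fallback sets out from 15 and sets C2 in a C–C bond-forming step instead. Reduction of the morpholine amide with Cp2Zr(H)Cl (THF, rt) would give the hydroxy enal (2E,5S,6E,10E)-13-[(tert-butyldimethylsilyl)oxy]-5-hydroxy-3,7,11-trimethyltrideca-2,6,10-trienal F6. Catalytic asymmetric alkynylation of F6 with 16, Me2Zn and a C2-symmetric bis(diphenylprolinol)-p-cresol ligand (antipode chosen for the S carbinol), a method that works well on conjugated aldehydes, returns to the route at 19.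

**Step 16.** The most likely failure is allyl–allyl coupling of the π-allylpalladium intermediate with the product stannane, or slow ionisation of the C6 allylic acetate by zerovalent palladium. The fallback sets out from 25 and avoids palladium altogether. A Barbier-type stannylation (zinc dust, Bu3SnCl, THF/sat. aq. NH4Cl, rt), in which the allylzinc species formed at C17 is trapped by the tin chloride, returns to the route at 26 without any new compound.

## Further compounds

F1 | step 18 | (1E,4S,5E,9E)-1-[(2S)-4-(bromomethyl)-5-oxo-2,5-dihydrofuran-2-yl]-2,6,10-trimethyl-12-oxododeca-1,5,9-trien-4-yl acetate | O=CC/C(C)=C/CC/C(C)=C/[C@@H](OC(C)=O)C/C(C)=C/[C@@H]1OC(=O)C(CBr)=C1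
F2 | step 18 | 14-epi-kericembrenolide D | C=C1C(=O)O[C@H]2/C=C(\C)C[C@H](OC(C)=O)/C=C(\C)CC/C=C(\C)C[C@@H](O)[C@H]12
F3 | step 18 | 14-O-formate of kericembrenolide D | C=C1C(=O)O[C@H]2/C=C(\C)C[C@H](OC(C)=O)/C=C(\C)CC/C=C(\C)C[C@H](OC=O)[C@H]12
F4 | step 8 | racemic (2E,6E,10E)-13-[(tert-butyldimethylsilyl)oxy]-5-hydroxy-3,7,11-trimethyl-1-(morpholin-4-yl)trideca-2,6,10-trien-1-one | CC(C)(C)[Si](C)(C)OCC/C(C)=C/CC/C(C)=C/C(O)C/C(C)=C/C(=O)N1CCOCC1
F5 | step 8 | (2E,6E,10E)-13-[(tert-butyldimethylsilyl)oxy]-3,7,11-trimethyl-1-(morpholin-4-yl)trideca-2,6,10-triene-1,5-dione | CC(C)(C)[Si](C)(C)OCC/C(C)=C/CC/C(C)=C/C(=O)C/C(C)=C/C(=O)N1CCOCC1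
F6 | step 10 | (2E,5S,6E,10E)-13-[(tert-butyldimethylsilyl)oxy]-5-hydroxy-3,7,11-trimethyltrideca-2,6,10-trienal | CC(C)(C)[Si](C)(C)OCC/C(C)=C/CC/C(C)=C/[C@@H](O)C/C(C)=C/C=O
F0 | step 16 | none | none
A1 | alternative 1 | methyl (2E,4S,6E,10E,12S,14E)-12-acetoxy-2-(bromomethyl)-4-[(tert-butyldimethylsilyl)oxy]-6,10,14-trimethyl-16-oxohexadeca-2,6,10,14-tetraenoate | COC(=O)/C(CBr)=C\[C@@H](O[Si](C)(C)C(C)(C)C)C/C(C)=C/CC/C(C)=C/[C@@H](OC(C)=O)C/C(C)=C/C=O
A2 | alternative 2 | 17-membered cyclic allylic ether (oxygen between C14 and C17; tert-butyldimethylsilyl ethers at the C2, C6 and C16 oxygens; C2 cis to C17 across C1=C15) | O1C/C(CO[Si](C)(C)C(C)(C)C)=C\[C@@H](O[Si](C)(C)C(C)(C)C)/C=C(\C)C[C@H](O[Si](C)(C)C(C)(C)C)/C=C(\C)CC/C=C(\C)CC1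
A3 | alternative 3 | seco-diyne: trans-4,5-disubstituted 3-methylidene-γ-butyrolactone with a prop-1-ynyl group on C2 and a methyl-capped alkyne at C4/C5, C14 tert-butyldimethylsilyl ether, free C6 hydroxyl | C=C1C(=O)O[C@@H](C#CC)[C@@H]1[C@@H](O[Si](C)(C)C(C)(C)C)C/C(C)=C/CC/C(C)=C/[C@@H](O)CC#CC
A4 | alternative 3 | 14-membered cycloalkyne (C3≡C4) with the fused α-methylene lactone, C14 tert-butyldimethylsilyl ether and free C6 hydroxyl | C=C1C(=O)O[C@H]2C#CC[C@H](O)/C=C(\C)CC/C=C(\C)C[C@H](O[Si](C)(C)C(C)(C)C)[C@H]12
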